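**Remark on the chemistry.** The lactone atoms are called O1, C2 (carbonyl), C3, C4 and C5, and the carbinol carbon on C4 is called C7. Methyl (R)-glycidate 3 is assumed to be bought as a chiral-pool reagent. Ring A and C3 are built from an aryl Grignard reagent and 3 instead of from an aldehyde-derived keto acid; this is shorter, fixes the configuration without an asymmetric reduction, and lets one aryl bromide serve both rings. Compounds are numbered 1–21 in the order of the steps; the full list follows step 11.

## Analysis of the target

The target is a 3,4-disubstituted γ-butyrolactone of the dibenzylbutyrolactone lignan type: C3 carries the 4-hydroxy-3-methoxybenzyl group (ring A), and C4 carries the secondary carbinol carbon C7, which bears ring B, a second 4-hydroxy-3-methoxyphenyl group. There are three contiguous stereocentres, C3 (R), C4 (R) and C7 (S). The two ring substituents are trans, and C7 lies outside the ring, so ring geometry does not fix its relation to C4. The most fragile element is the p-hydroxybenzylic alcohol at C7: acid ionises it to a cation that ring A can trap, and base can lead to a quinone methide or to transfer of the lactone acyl group from O1 to the C7 oxygen. C3 is α to the carbonyl and can be epimerised by base, and both phenols must be masked in every organometallic step. The difficulty is to set three adjacent centres on a small, flexible frame while keeping acid away from the carbinol and base away from the lactone. The strategy rests on the fact that C4 carries two one-carbon oxygenated arms, C5 and C7. While both are hydroxymethyl groups, C4 is not a stereocentre; the arm that closes onto C2 defines its configuration, and if that choice is reversible, C3 alone decides C4 through the preference of the ring for the trans arrangement.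

## Retrosynthetic reasoning

**21 to 20.** The last operation removes the two aryl silyl ethers of 20, the bis-silyl ether of the target. No skeletal bond is cut. The phenols are unmasked only at the end because the free p-hydroxybenzylic carbinol is the most labile part of 21. The forward step must cleave Si–O with buffered fluoride without ionising C7 or epimerising C3.

**20 to 16 and 19.** The bond between C7 and ring B is cut, leading to the lactone aldehyde 16 and the arylzinc reagent 19, which comes from bromide 2. This cut keeps the natural polarity: a formyl carbon is the electrophile, whereas a cut at C4–C7 would need a homoenolate at C4. More important, C7 becomes a carbinol only after the lactone exists, so ring closure never has to choose between an oxygen on C5 and one on C7, and no acid meets the benzylic alcohol. The forward step must deliver the aryl group to one face of the formyl group under control of a chiral ligand.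

**16 to 15.** The aldehyde is traced to the primary alcohol of the trans hydroxymethyl lactone 15. This only adjusts the oxidation level; the forward oxidation must be non-basic so that C4 and C3 are left alone.

**15 to 12.** The lactone C2–O1 bond is cut, giving the tert-butyl ester diol 12, in which C4 bears two identical hydroxymethyl arms and is not stereogenic. This removes the need for a separate asymmetric step at C4: only C3 has to be made, and C4 is created when the ring closes. The forward reaction must cleave the tert-butyl ester, close the γ-lactone onto either arm, and keep the two lactones 14 and 15 in exchange until the trans isomer dominates. C3 must stay untouched, which requires acid and excludes base.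

**12 to 11.** The two hydroxymethyl arms are traced to the two methyl esters of the triester 11. A hydride reduction must take both methyl esters and leave the hindered tert-butyl ester, so that the carboxyl destined to become C2 is held back until the key step.

**11 to 8 and 9.** The C3–C4 bond is cut between a malonate carbanion (from dimethyl malonate 9) and the α-triflyloxy ester 8. This is the one skeletal bond next to the only stereocentre that has to be bought. An SN2 displacement with inversion transfers the configuration of a lactate to C3, and it delivers C4 already carrying its two equivalent arms.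

**8 to 7, 6 and 5.** The triflate 8 comes from the tert-butyl lactate 7 without touching the C–O bond. The tert-butyl ester is traced through the acid 6 to the methyl ester 5, because the chiral-pool epoxide is available as its methyl ester. The two forward steps must exchange the ester without base strong enough to remove the aryl silyl group.

**5 to 2 and 3.** The bond between ring A and its benzylic carbon is cut, giving the Grignard reagent 4 from bromide 2 and methyl (R)-glycidate 3. The epoxide is opened at its unsubstituted carbon, so the stereocentre of 3 passes unchanged into the lactate and no asymmetric step is needed.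

**2 to 1.** Bromide 2 is the silyl ether of 4-bromo-2-methoxyphenol 1 and is used twice, for ring A and for ring B.

## Alternatives that were turned down

**Alternative 1: insertion of the carbinol carbon by boronic ester homologation.**
- Disconnection: the C4–C7 and C7–aryl bonds are both made on boron.
- Forward key step: a secondary boronic ester with boron on C4, A2 (drawn as the pinacol ester; a chiral diol on boron would be needed for reagent control), takes up a dichloromethyl carbenoid. C4 migrates to the new carbon, the Grignard reagent 4 displaces the second chloride in a further 1,2-shift, and peroxide replaces boron by hydroxyl to give the open-chain ester A1.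
- For: C7 is made by stereospecific migrations under control of the diol on boron, independent of any bias from C3 and C4. On this point it is stronger than the chosen route, where a ligand may have to override the substrate.
- Against:
  - No ring is formed. After removal of the triethylsilyl group, A1 has two hydroxyls γ to the ester, on C5 and on C7, so lactonisation must choose between them.
  - The acid needed for the tert-butyl ester meets the electron-rich benzylic alcohol.
  - A2 already contains C3 and C4 as defined centres, so the problem the chosen route solves by equilibration is only moved upstream.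
  - A boronate with a β-silyloxy group can fragment by β-elimination once the ate complex forms.
- Comparison: the sequence is clearly longer. The chosen strategy offers ring closure before C7 exists, so there is no regiochemical question, and it sets C4 without a reagent.

**Alternative 2: oxidative ring expansion of a 3-substituted cyclobutanone.**
- Disconnection: oxygen is inserted between C2 and C5 of a four-membered ketone, and C3 is benzylated afterwards.
- Forward key step: cyclobutanone A4, which already carries the silylated (S)-carbinol, is treated with a chiral catalyst and aqueous peroxide (Baeyer–Villiger oxidation). One of the two α-methylenes migrates to oxygen and gives lactone A3. Alkylation of its enolate with the benzylic bromide A5, trans to the C4 substituent, would complete the skeleton.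
- For: ring and C4 are made in one catalytic step. The trans-selective alkylation of a β-substituted butyrolactone enolate is highly dependable, and C7 is set early by a simple ketone reduction. In step count this route is as short as the chosen one or shorter, and at C3 and C7 it is stronger.
- Against:
  - With C7 present, the catalyst must distinguish two diastereotopic methylenes next to an existing centre, and enantioselective oxidations of this kind are sensitive to the 3-substituent.
  - Peroxide and acid meet two electron-rich aryl ethers and a benzylic silyl ether.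
  - A wrong C4 cannot be corrected afterwards.
  - A5 is a labile, quinone-methide-prone halide.
- Comparison: the chosen strategy needs no enantioselective catalyst for C3 and C4, because these come from the chiral pool and from thermodynamics, and it never carries the benzylic oxygen through peroxide or enolate chemistry.

**Alternative 3: hydroboration of a methylene group on C4.**
- Disconnection: the C4–H bond and the C5–O1–C2 linkage.
- Forward key step: alkene A7, with C3 and C7 in place, is hydroborated with RhCl(PPh3)3 and a catechol-derived borane. Hydrogen goes to C4 and boron to C5; oxidation gives the C5 alcohol, which closes onto the methyl ester to give A6, the fully silylated target.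
- For: this is the most convergent plan. Both rings and two stereocentres are assembled before the ring closes, and A6 is one step from 21. On convergence it is stronger than the chosen route.
- Against:
  - C4 is set by irreversible hydride delivery to an alkene face flanked by two allylic stereocentres whose preferences need not agree, and nothing can repair it later.
  - 1,1-Disubstituted alkenes react slowly in the catalysed reaction, which leaves room for the uncatalysed pathway with different selectivity.
  - A rhodium hydride may isomerise the alkene into conjugation with the ester, which would erase C3.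
  - The alkaline peroxide work-up threatens the ester α-centre and the aryl silyl ethers.
- Comparison: the chosen strategy sets C4 under equilibrium control, which corrects itself and depends only on C3.

Key step: step 8

## Route

Step 1
Reactants: 1 4-bromo-2-methoxyphenol
Product: 2 (4-bromo-2-methoxyphenoxy)(tert-butyl)dimethylsilane
Conditions: TBSCl, imidazole, DMF, rt
Reagents that add atoms: tert-butyldimethylsilyl chloride, CC(C)(C)[Si](C)(C)Cl
Why: Silylation of a phenol with a silyl chloride and imidazole; the ether masks the acidic hydroxyl for the organometallic steps, and this one bromide supplies both aromatic rings.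

Step 2
Reactants: 2 (4-bromo-2-methoxyphenoxy)(tert-butyl)dimethylsilane; 3 methyl (R)-glycidate
Product: 5 methyl (2R)-3-[4-(tert-butyldimethylsilyloxy)-3-methoxyphenyl]-2-hydroxypropanoate, via arylmagnesium bromide 4 (not isolated)
Conditions: Mg, THF, 40 °C; then CuBr·SMe2 (10 mol %), 3, THF, −40 to −20 °C
Reagents that add atoms: none
Why: Grignard formation followed by copper-catalysed SN2 opening of the epoxide at its unsubstituted carbon, which at low temperature is faster than addition to the ester. The stereocentre of 3 is not touched, so its (R) configuration becomes that of the lactate.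

Step 3
Reactants: 5 methyl (2R)-3-[4-(tert-butyldimethylsilyloxy)-3-methoxyphenyl]-2-hydroxypropanoate
Product: 6 (2R)-3-[4-(tert-butyldimethylsilyloxy)-3-methoxyphenyl]-2-hydroxypropanoic acid
Conditions: Me3SnOH, 1,2-dichloroethane, 70 °C; then dilute aq. HCl
Reagents that add atoms: trimethyltin hydroxide, C[Sn](C)(C)O
Why: Tin hydroxide-mediated hydrolysis of a methyl ester under nearly neutral conditions; it should spare the base-labile aryl silyl ether and the α-stereocentre, which aqueous hydroxide would put at risk.

Step 4
Reactants: 6 (2R)-3-[4-(tert-butyldimethylsilyloxy)-3-methoxyphenyl]-2-hydroxypropanoic acid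
Product: 7 tert-butyl (2R)-3-[4-(tert-butyldimethylsilyloxy)-3-methoxyphenyl]-2-hydroxypropanoate
Conditions: tert-butyl 2,2,2-trichloroacetimidate, cyclohexane/CH2Cl2, rt
Reagents that add atoms: tert-butyl 2,2,2-trichloroacetimidate, CC(C)(C)OC(=N)C(Cl)(Cl)Cl
Why: Esterification by an imidate: the carboxylic acid protonates the reagent and is O-alkylated by the tert-butyl group. Without added acid catalyst the secondary alcohol should not be etherified.

Step 5
Reactants: 7 tert-butyl (2R)-3-[4-(tert-butyldimethylsilyloxy)-3-methoxyphenyl]-2-hydroxypropanoate
Product: 8 tert-butyl (2R)-3-[4-(tert-butyldimethylsilyloxy)-3-methoxyphenyl]-2-[(trifluoromethanesulfonyl)oxy]propanoate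
Conditions: Tf2O, 2,6-lutidine, CH2Cl2, −78 °C
Reagents that add atoms: trifluoromethanesulfonic anhydride, O=S(=O)(OS(=O)(=O)C(F)(F)F)C(F)(F)F
Why: O-Sulfonylation of the alcohol; the C–O bond is not broken, so the configuration is retained. The triflate is kept cold and used without purification.

Step 6
Reactants: 8 tert-butyl (2R)-3-[4-(tert-butyldimethylsilyloxy)-3-methoxyphenyl]-2-[(trifluoromethanesulfonyl)oxy]propanoate; 9 dimethyl malonate
Product: 11 2-tert-butyl 1,1-dimethyl (2R)-3-[4-(tert-butyldimethylsilyloxy)-3-methoxyphenyl]propane-1,1,2-tricarboxylate, via sodium dimethyl malonate 10 (not isolated)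
Conditions: 9, NaH, THF, 0 °C; then 8, −20 °C to rt
Reagents that add atoms: none
Why: SN2 displacement of an α-triflyloxy ester by a malonate carbanion with inversion at C3; the neighbouring ester accelerates direct substitution and disfavours ionisation. The descriptor stays (R) although the centre is inverted, because the departing oxygen ranked first and the incoming carbon ranks second.

Step 7
Reactants: 11 2-tert-butyl 1,1-dimethyl (2R)-3-[4-(tert-butyldimethylsilyloxy)-3-methoxyphenyl]propane-1,1,2-tricarboxylate
Product: 12 tert-butyl (2R)-2-[4-(tert-butyldimethylsilyloxy)-3-methoxybenzyl]-4-hydroxy-3-(hydroxymethyl)butanoate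
Conditions: LiBH4, THF, 0 °C to rt
Reagents that add atoms: none
Why: Chemoselective borohydride reduction: LiBH4 reduces methyl esters to primary alcohols, while the hindered tert-butyl ester reacts far more slowly. C4 now carries two identical hydroxymethyl arms and is not a stereocentre.

Step 8
Reactants: 12 tert-butyl (2R)-2-[4-(tert-butyldimethylsilyloxy)-3-methoxybenzyl]-4-hydroxy-3-(hydroxymethyl)butanoate
Product: 15 (3R,4S)-3-[4-(tert-butyldimethylsilyloxy)-3-methoxybenzyl]-4-(hydroxymethyl)dihydrofuran-2(3H)-one (trans), via dihydroxy acid 13 (not isolated), via cis lactone 14 (not isolated)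
Conditions: TsOH·H2O (0.3 equiv), toluene (0.05 M), 80 °C, closed flask
Reagents that add atoms: none
Why: TsOH protonates the tert-butyl ester, which loses 2-methylpropene by alkyl–oxygen cleavage to give the dihydroxy acid 13; either primary hydroxyl then adds to the protonated carboxyl in a 5-exo-trig closure that forms the C2–O1 bond and the γ-lactone, giving 14 and 15. The closest known reaction types are the acid lactonisation of γ-hydroxy tert-butyl esters and acyl migration in monoacylated 1,3-diols. The two lactones differ only in which arm has become C5, so their interconversion inverts C4 without breaking a bond to it: the free hydroxymethyl group of one lactone can add to C2 to give a bridged orthoacid (a 2,6-dioxabicyclo[2.2.1]heptan-1-ol) that collapses to the other, and the water kept in the flask can also reopen either lactone to 13. C4 is therefore set under thermodynamic control by the fixed C3 centre, the trans lactone 15 placing the ring A benzyl group and the hydroxymethyl group on opposite faces. C3 is not touched, because acid at this temperature should not enolise the lactone; base is avoided, since epimerisation of 14 at C3 would lead into the enantiomeric series. The selectivity needed is trans over cis at C4, and it is secured by reversibility, not by a reagent; 15 is expected to dominate clearly but not exclusively, and residual 14 can be separated and returned to the same conditions. The aryl silyl ether is expected to survive catalytic sulfonic acid in toluene.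

Step 9
Reactants: 15 (3R,4S)-3-[4-(tert-butyldimethylsilyloxy)-3-methoxybenzyl]-4-(hydroxymethyl)dihydrofuran-2(3H)-one
Product: 16 (3R,4R)-4-[4-(tert-butyldimethylsilyloxy)-3-methoxybenzyl]-5-oxotetrahydrofuran-3-carbaldehyde
Conditions: Dess–Martin periodinane, CH2Cl2, 0 °C to rt
Reagents that add atoms: none
Why: Dess–Martin oxidation of a primary alcohol to the aldehyde under non-basic conditions. The aldehyde is used crude; should C4 epimerise, the trans isomer is the favoured one, and ring opening by β-elimination of O1 would be the reverse of a 5-endo-trig closure.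

Step 10
Reactants: 16 (3R,4R)-4-[4-(tert-butyldimethylsilyloxy)-3-methoxybenzyl]-5-oxotetrahydrofuran-3-carbaldehyde; 2 (4-bromo-2-methoxyphenoxy)(tert-butyl)dimethylsilane
Product: 20 (3R,4R)-3-[4-(tert-butyldimethylsilyloxy)-3-methoxybenzyl]-4-{(S)-[4-(tert-butyldimethylsilyloxy)-3-methoxyphenyl](hydroxy)methyl}dihydrofuran-2(3H)-one, via aryllithium 17 (not isolated), via arylzinc chloride 18 (not isolated), via aryl(butyl)zinc 19 (not isolated)
Conditions: 2, n-BuLi, t-BuOMe, −78 to 0 °C; ZnCl2; n-BuLi; TEEDA (N,N,N',N'-tetraethylethylenediamine); (+)-MIB [(2R)-3-exo-morpholinoisoborneol] (10 mol %), 16, toluene, 0 °C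
Reagents that add atoms: none
Why: Lithium–bromine exchange, transmetalation to zinc and alkylation give the mixed reagent 19, whose aryl group is transferred to the aldehyde within the chiral zinc aminoalkoxide formed from the ligand (catalytic asymmetric arylzinc addition). The (2R)-ligand is chosen to deliver the aryl group to the Re face of the formyl group (O > C4 > H), which gives the (S)-carbinol, by analogy with the Si-face delivery of the (2S)-ligand in aldehyde alkylations. TEEDA binds LiCl and suppresses the unselective background addition, and organozinc reagents do not attack the lactone.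

Step 11
Reactants: 20 (3R,4R)-3-[4-(tert-butyldimethylsilyloxy)-3-methoxybenzyl]-4-{(S)-[4-(tert-butyldimethylsilyloxy)-3-methoxyphenyl](hydroxy)methyl}dihydrofuran-2(3H)-one
Product: 21 (3R,4R)-4-[(S)-hydroxy(4-hydroxy-3-methoxyphenyl)methyl]-3-(4-hydroxy-3-methoxybenzyl)dihydrofuran-2(3H)-one
Conditions: TBAF, AcOH (1:1), THF, 0 °C
Reagents that add atoms: none
Why: Fluoride cleavage of the two aryl silyl ethers. The acetic acid buffer keeps the phenols protonated, which should prevent quinone methide formation at C7, epimerisation at C3 and acyl transfer of the lactone to the C7 oxygen.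

## Compound list

1 | 4-bromo-2-methoxyphenol | COc1cc(Br)ccc1O | starting material
2 | (4-bromo-2-methoxyphenoxy)(tert-butyl)dimethylsilane | COc1cc(Br)ccc1O[Si](C)(C)C(C)(C)C | intermediate
3 | methyl (R)-glycidate, methyl (2R)-oxirane-2-carboxylate | COC(=O)[C@H]1CO1 | starting material
4 | [4-(tert-butyldimethylsilyloxy)-3-methoxyphenyl]magnesium bromide | COc1cc([Mg]Br)ccc1O[Si](C)(C)C(C)(C)C | intermediate (not isolated)
5 | methyl (2R)-3-[4-(tert-butyldimethylsilyloxy)-3-methoxyphenyl]-2-hydroxypropanoate | COc1cc(C[C@@H](O)C(=O)OC)ccc1O[Si](C)(C)C(C)(C)C | intermediate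
6 | (2R)-3-[4-(tert-butyldimethylsilyloxy)-3-methoxyphenyl]-2-hydroxypropanoic acid | COc1cc(C[C@@H](O)C(=O)O)ccc1O[Si](C)(C)C(C)(C)C | intermediate
7 | tert-butyl (2R)-3-[4-(tert-butyldimethylsilyloxy)-3-methoxyphenyl]-2-hydroxypropanoate | COc1cc(C[C@@H](O)C(=O)OC(C)(C)C)ccc1O[Si](C)(C)C(C)(C)C | intermediate
8 | tert-butyl (2R)-3-[4-(tert-butyldimethylsilyloxy)-3-methoxyphenyl]-2-[(trifluoromethanesulfonyl)oxy]propanoate | COc1cc(C[C@@H](OS(=O)(=O)C(F)(F)F)C(=O)OC(C)(C)C)ccc1O[Si](C)(C)C(C)(C)C | intermediate
9 | dimethyl malonate | COC(=O)CC(=O)OC | starting material
10 | sodium dimethyl malonate | [Na+].COC(=O)[CH-]C(=O)OC | intermediate (not isolated)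
11 | 2-tert-butyl 1,1-dimethyl (2R)-3-[4-(tert-butyldimethylsilyloxy)-3-methoxyphenyl]propane-1,1,2-tricarboxylate | COc1cc(C[C@H](C(C(=O)OC)C(=O)OC)C(=O)OC(C)(C)C)ccc1O[Si](C)(C)C(C)(C)C | intermediate
12 | tert-butyl (2R)-2-[4-(tert-butyldimethylsilyloxy)-3-methoxybenzyl]-4-hydroxy-3-(hydroxymethyl)butanoate | COc1cc(C[C@H](C(CO)CO)C(=O)OC(C)(C)C)ccc1O[Si](C)(C)C(C)(C)C | intermediate
13 | (2R)-2-[4-(tert-butyldimethylsilyloxy)-3-methoxybenzyl]-4-hydroxy-3-(hydroxymethyl)butanoic acid | COc1cc(C[C@H](C(CO)CO)C(=O)O)ccc1O[Si](C)(C)C(C)(C)C | intermediate (not isolated)
14 | (3R,4R)-3-[4-(tert-butyldimethylsilyloxy)-3-methoxybenzyl]-4-(hydroxymethyl)dihydrofuran-2(3H)-one (cis) | COc1cc(C[C@H]2C(=O)OC[C@H]2CO)ccc1O[Si](C)(C)C(C)(C)C | intermediate (not isolated)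
15 | (3R,4S)-3-[4-(tert-butyldimethylsilyloxy)-3-methoxybenzyl]-4-(hydroxymethyl)dihydrofuran-2(3H)-one (trans) | COc1cc(C[C@H]2C(=O)OC[C@@H]2CO)ccc1O[Si](C)(C)C(C)(C)C | intermediate
16 | (3R,4R)-4-[4-(tert-butyldimethylsilyloxy)-3-methoxybenzyl]-5-oxotetrahydrofuran-3-carbaldehyde | COc1cc(C[C@H]2C(=O)OC[C@@H]2C=O)ccc1O[Si](C)(C)C(C)(C)C | intermediate
17 | [4-(tert-butyldimethylsilyloxy)-3-methoxyphenyl]lithium | [Li]c1ccc(O[Si](C)(C)C(C)(C)C)c(OC)c1 | intermediate (not isolated)
18 | [4-(tert-butyldimethylsilyloxy)-3-methoxyphenyl]zinc chloride | Cl[Zn]c1ccc(O[Si](C)(C)C(C)(C)C)c(OC)c1 | intermediate (not isolated)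
19 | butyl[4-(tert-butyldimethylsilyloxy)-3-methoxyphenyl]zinc | CCCC[Zn]c1ccc(O[Si](C)(C)C(C)(C)C)c(OC)c1 | intermediate (not isolated)
20 | (3R,4R)-3-[4-(tert-butyldimethylsilyloxy)-3-methoxybenzyl]-4-{(S)-[4-(tert-butyldimethylsilyloxy)-3-methoxyphenyl](hydroxy)methyl}dihydrofuran-2(3H)-one | COc1cc(C[C@H]2C(=O)OC[C@@H]2[C@H](O)c2ccc(O[Si](C)(C)C(C)(C)C)c(OC)c2)ccc1O[Si](C)(C)C(C)(C)C | intermediate
21 | (3R,4R)-4-[(S)-hydroxy(4-hydroxy-3-methoxyphenyl)methyl]-3-(4-hydroxy-3-methoxybenzyl)dihydrofuran-2(3H)-one | COc1cc(C[C@H]2C(=O)OC[C@@H]2[C@H](O)c2ccc(O)c(OC)c2)ccc1O | target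

## Step count and least certain steps

Total: 11 steps. Longest linear sequence: 11 steps (1 to 21); bromide 2 enters twice, in steps 2 and 10.

**Step 8 (key step).**
- Most likely problem: incomplete convergence on the trans lactone. Either the exchange of the two arms is slow, because the bridged orthoacid is strained and little water is present, or the equilibrium leaves a substantial share of the cis isomer. Lesser risks are partial loss of the aryl silyl group and tert-butylation of ring A by the departing cation.
- Fallback: the mixture of 14 and 15 is oxidised as in step 9 to 16 together with its C4 epimer, (3S,4R)-4-[4-(tert-butyldimethylsilyloxy)-3-methoxybenzyl]-5-oxotetrahydrofuran-3-carbaldehyde F1. In these aldehydes C4 is α to the formyl group, so a tertiary amine (Et3N, CH2Cl2, rt) equilibrates it by enolisation instead of acyl transfer. C3, a far less acidic lactone α-carbon, stays fixed. The route is rejoined at 16.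

**Step 10.**
- Most likely problem: poor facial selectivity. A steric Felkin–Anh reading of 16, with C3 as the larger α-substituent, points to attack on the Si face, so the ligand probably has to override the substrate (mismatched pairing). Further risks are epimerisation at C4 of the aldehyde and acyl transfer of the lactone to the new zinc alkoxide.
- Fallback: 16 is treated with the Grignard reagent 4 (made from 2 as in step 2) in THF at −78 °C. This gives 20 mixed with its C7 epimer, (3R,4R)-3-[4-(tert-butyldimethylsilyloxy)-3-methoxybenzyl]-4-{(R)-[4-(tert-butyldimethylsilyloxy)-3-methoxyphenyl](hydroxy)methyl}dihydrofuran-2(3H)-one F2. The mixture is oxidised with Dess–Martin periodinane to the aryl ketone (3R,4R)-3-[4-(tert-butyldimethylsilyloxy)-3-methoxybenzyl]-4-[4-(tert-butyldimethylsilyloxy)-3-methoxybenzoyl]dihydrofuran-2(3H)-one F3. Corey–Bakshi–Shibata reduction with (R)-2-methyl-CBS-oxazaborolidine and BH3·SMe2 in THF at −20 °C returns the route to 20. In the ketone, reagent and substrate bias should agree, since hydride now enters on the face that the aryl group would take in the aldehyde.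

**Step 6.**
- Most likely problem: E2 elimination of the triflate to the cinnamate, with the malonate acting as a base on the benzylic hydrogens, and erosion of configurational purity through participation of the electron-rich ring A or through triflate exchange.
- Fallback: the C3–C4 bond is made by enamine catalysis instead of SN2.
  - Bromide 2 is coupled with allyl alcohol under phosphine-free Heck conditions (Pd(OAc)2, Bu4NCl, NaHCO3, DMF, 60 °C) to give 3-[4-(tert-butyldimethylsilyloxy)-3-methoxyphenyl]propanal F4.
  - Enantioselective α-alkylation with dimethyl bromomalonate gives dimethyl 2-{(2R)-1-[4-(tert-butyldimethylsilyloxy)-3-methoxyphenyl]-3-oxopropan-2-yl}propanedioate F5. The conditions are a chiral imidazolidinone catalyst (the enantiomer that gives the (R)-aldehyde), Ru(bpy)3Cl2, 2,6-lutidine, DMF and visible light.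
  - Pinnick oxidation (NaClO2, NaH2PO4, 2-methyl-2-butene, t-BuOH/H2O) gives (2R)-2-[4-(tert-butyldimethylsilyloxy)-3-methoxybenzyl]-4-methoxy-3-(methoxycarbonyl)-4-oxobutanoic acid F6.
  - LiBH4 in THF reduces the two methyl esters while the lithium carboxylate is inert. Acidification gives the dihydroxy acid 13, where the route is rejoined under the conditions of step 8.

**Step 7.**
- Most likely problem: over-reduction. A first-formed alkoxide may close onto the tert-butyl ester, and the lactone so formed would be reduced on to a triol. Retro-aldol loss of formaldehyde from the half-reduced β-hydroxy ester is a second risk.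
- Fallback: the arms are distinguished from the tert-butyl ester by functional group instead of by rate.
  - Triflate 8 is displaced with sodium dibenzyl malonate (dibenzyl malonate, NaH, THF) as in step 6 to give 1,1-dibenzyl 2-tert-butyl (2R)-3-[4-(tert-butyldimethylsilyloxy)-3-methoxyphenyl]propane-1,1,2-tricarboxylate F7.
  - Hydrogenolysis (H2, Pd/C, EtOAc) gives 2-{(2R)-1-tert-butoxy-3-[4-(tert-butyldimethylsilyloxy)-3-methoxyphenyl]-1-oxopropan-2-yl}propanedioic acid F8.
  - BH3·SMe2 in THF at 0 °C reduces the two carboxylic acids and leaves the ester, which returns the route to 12.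

## Further compounds

F1 | step 8 | (3S,4R)-4-[4-(tert-butyldimethylsilyloxy)-3-methoxybenzyl]-5-oxotetrahydrofuran-3-carbaldehyde | COc1cc(C[C@H]2C(=O)OC[C@H]2C=O)ccc1O[Si](C)(C)C(C)(C)C
F2 | step 10 | (3R,4R)-3-[4-(tert-butyldimethylsilyloxy)-3-methoxybenzyl]-4-{(R)-[4-(tert-butyldimethylsilyloxy)-3-methoxyphenyl](hydroxy)methyl}dihydrofuran-2(3H)-one | COc1cc(C[C@H]2C(=O)OC[C@@H]2[C@@H](O)c2ccc(O[Si](C)(C)C(C)(C)C)c(OC)c2)ccc1O[Si](C)(C)C(C)(C)C
F3 | step 10 | (3R,4R)-3-[4-(tert-butyldimethylsilyloxy)-3-methoxybenzyl]-4-[4-(tert-butyldimethylsilyloxy)-3-methoxybenzoyl]dihydrofuran-2(3H)-one | COc1cc(C[C@H]2C(=O)OC[C@@H]2C(=O)c2ccc(O[Si](C)(C)C(C)(C)C)c(OC)c2)ccc1O[Si](C)(C)C(C)(C)C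
F4 | step 6 | 3-[4-(tert-butyldimethylsilyloxy)-3-methoxyphenyl]propanal | COc1cc(CCC=O)ccc1O[Si](C)(C)C(C)(C)C
F5 | step 6 | dimethyl 2-{(2R)-1-[4-(tert-butyldimethylsilyloxy)-3-methoxyphenyl]-3-oxopropan-2-yl}propanedioate | COc1cc(C[C@H](C(C(=O)OC)C(=O)OC)C=O)ccc1O[Si](C)(C)C(C)(C)C
F6 | step 6 | (2R)-2-[4-(tert-butyldimethylsilyloxy)-3-methoxybenzyl]-4-methoxy-3-(methoxycarbonyl)-4-oxobutanoic acid | COc1cc(C[C@H](C(C(=O)OC)C(=O)OC)C(=O)O)ccc1O[Si](C)(C)C(C)(C)C
F7 | step 7 | 1,1-dibenzyl 2-tert-butyl (2R)-3-[4-(tert-butyldimethylsilyloxy)-3-methoxyphenyl]propane-1,1,2-tricarboxylate | COc1cc(C[C@H](C(C(=O)OCc2ccccc2)C(=O)OCc2ccccc2)C(=O)OC(C)(C)C)ccc1O[Si](C)(C)C(C)(C)C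
F8 | step 7 | 2-{(2R)-1-tert-butoxy-3-[4-(tert-butyldimethylsilyloxy)-3-methoxyphenyl]-1-oxopropan-2-yl}propanedioic acid | COc1cc(C[C@H](C(C(=O)O)C(=O)O)C(=O)OC(C)(C)C)ccc1O[Si](C)(C)C(C)(C)C
A1 | alternative 1 | tert-butyl (2R,3R,4S)-2-[4-(tert-butyldimethylsilyloxy)-3-methoxybenzyl]-4-[4-(tert-butyldimethylsilyloxy)-3-methoxyphenyl]-4-hydroxy-3-[(triethylsilyloxy)methyl]butanoate | COc1cc(C[C@@H](C(=O)OC(C)(C)C)[C@H](CO[Si](CC)(CC)CC)[C@H](O)c2ccc(O[Si](C)(C)C(C)(C)C)c(OC)c2)ccc1O[Si](C)(C)C(C)(C)C
A2 | alternative 1 | tert-butyl (2R,3R)-2-[4-(tert-butyldimethylsilyloxy)-3-methoxybenzyl]-3-(4,4,5,5-tetramethyl-1,3,2-dioxaborolan-2-yl)-4-(triethylsilyloxy)butanoate | COc1cc(C[C@@H](C(=O)OC(C)(C)C)[C@H](CO[Si](CC)(CC)CC)B2OC(C)(C)C(C)(C)O2)ccc1O[Si](C)(C)C(C)(C)C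
A3 | alternative 2 | (4R)-4-{(S)-[4-(tert-butyldimethylsilyloxy)-3-methoxyphenyl](tert-butyldimethylsilyloxy)methyl}dihydrofuran-2(3H)-one | O=C1C[C@H](CO1)[C@H](O[Si](C)(C)C(C)(C)C)c1ccc(O[Si](C)(C)C(C)(C)C)c(OC)c1
A4 | alternative 2 | 3-{(S)-[4-(tert-butyldimethylsilyloxy)-3-methoxyphenyl](tert-butyldimethylsilyloxy)methyl}cyclobutan-1-one | O=C1CC(C1)[C@H](O[Si](C)(C)C(C)(C)C)c1ccc(O[Si](C)(C)C(C)(C)C)c(OC)c1
A5 | alternative 2 | [4-(bromomethyl)-2-methoxyphenoxy](tert-butyl)dimethylsilane | COc1cc(CBr)ccc1O[Si](C)(C)C(C)(C)C
A6 | alternative 3 | (3R,4R)-3-[4-(tert-butyldimethylsilyloxy)-3-methoxybenzyl]-4-{(S)-[4-(tert-butyldimethylsilyloxy)-3-methoxyphenyl](tert-butyldimethylsilyloxy)methyl}dihydrofuran-2(3H)-one | COc1cc(C[C@H]2C(=O)OC[C@@H]2[C@H](O[Si](C)(C)C(C)(C)C)c2ccc(O[Si](C)(C)C(C)(C)C)c(OC)c2)ccc1O[Si](C)(C)C(C)(C)C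
A7 | alternative 3 | methyl (2R)-2-[4-(tert-butyldimethylsilyloxy)-3-methoxybenzyl]-3-{(S)-[4-(tert-butyldimethylsilyloxy)-3-methoxyphenyl](tert-butyldimethylsilyloxy)methyl}but-3-enoate | COc1cc(C[C@@H](C(=O)OC)C(=C)[C@H](O[Si](C)(C)C(C)(C)C)c2ccc(O[Si](C)(C)C(C)(C)C)c(OC)c2)ccc1O[Si](C)(C)C(C)(C)C
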